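The cyclobutane ring (C1 CH–CO2Me, C2 CH–CO2H, C3 and C4 each C(CH3)(pyranone)) is treated as the saturated half of a bicyclo[2.2.0]hex-5-ene. Because the carboxyl carbons on C1 and C2 are cis, they can be tied together as the CH=CH unit of a fused cyclobutene and released late by oxidative cleavage. One photochemical 4π closure forges C1–C2, closes the four-membered ring and sets both C–H stereocentres. Its precursor is meso diene anhydride 6. The cis quaternary carbons of 6 (future C3/C4) carry the methyl groups and, as anhydride carbonyls, the future C6 atoms of both pyranones. Alkaloid-mediated methanolysis of a late meso anhydride fixes the absolute configuration.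

Key step: step 4

Remark (target numbering as above, C3 next to C2): 20 is (1R,2S,3R,4S). Both carboxyl carbons lie on the face of the two methyl groups and both pyranones on the opposite face, so 7 must carry its anhydride anti to the CH=CH bridge.

Assumption: for simple cis-fused succinic anhydrides quinidine is taken to give the (1R,2S)-2-(methoxycarbonyl)cycloalkane-1-carboxylic acid series, which matches 20 in space; if correlation shows the opposite sense, quinine replaces quinidine in step 13 with no other change.

Step 1
Reactants: 1 buta-1,3-diene; 2 2,3-dimethylmaleic anhydride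
Product: 3 cis-1,2-dimethylcyclohex-4-ene-1,2-dicarboxylic anhydride (meso)
Conditions: excess 1, PhMe, BHT (cat.), sealed vessel, 180 °C
Reagents that add atoms: none
Why: Thermal Diels–Alder reaction; the tetrasubstituted dienophile is sluggish but adds to unhindered butadiene at high temperature, and suprafacial addition carries the cis relation of the two methyl-bearing carbons (future C3/C4) into meso 3.

Step 2
Reactants: 3 cis-1,2-dimethylcyclohex-4-ene-1,2-dicarboxylic anhydride
Product: 4 (±)-trans-4,5-dibromo-cis-1,2-dimethylcyclohexane-1,2-dicarboxylic anhydride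
Conditions: Br2, CH2Cl2, 0 °C
Reagents that add atoms: bromine, BrBr
Why: Electrophilic anti addition through a bromonium ion gives the trans-dibromide as one racemic diastereomer (attack on either face leads to mirror images), and both C–Br centres are erased in step 3.

Step 3
Reactants: 4 (±)-trans-4,5-dibromo-cis-1,2-dimethylcyclohexane-1,2-dicarboxylic anhydride
Product: 6 cis-1,2-dimethylcyclohexa-3,5-diene-1,2-dicarboxylic anhydride (meso), via bromocyclohexene anhydride 5 (not isolated)
Conditions: DBU (3 equiv), PhMe, 80 °C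
Reagents that add atoms: none
Why: Twofold E2 dehydrobromination toward the ring CH2 groups, the only positions with anti-periplanar hydrogen, gives the conjugated diene, which cannot aromatise or migrate because both flanking carbons are quaternary, and the hindered anhydride should tolerate the non-nucleophilic amidine.

Step 4
Reactants: 6 cis-1,2-dimethylcyclohexa-3,5-diene-1,2-dicarboxylic anhydride
Product: 7 2,3-dimethylbicyclo[2.2.0]hex-5-ene-2,3-dicarboxylic anhydride (meso; anhydride anti to CH=CH and methyl groups syn to it)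
Conditions: hν (254 nm, quartz), Et2O (0.01 M), Ar, 0 °C
Reagents that add atoms: none
Why: π→π* excitation of the ring-locked s-cis diene triggers a disrotatory 4π electrocyclisation in which the diene termini (ring C3 and C6 of 6, the future C2 and C1) bond to each other while the inner diene carbons stay behind as the cyclobutene CH=CH. The closest known reaction type is the photochemical valence isomerisation of cis-1,2-dihydrophthalic anhydrides to bicyclo[2.2.0]hex-5-ene-2,3-dicarboxylic anhydrides. The single new σ bond closes the cyclobutane C1–C2–C3–C4, and with it the fused cyclobutene, in the photochemically allowed suprafacial disrotatory mode, the only one a six-membered ring can follow. C1 and C2 become cis to each other because both hydrogens turn to the same face, and their relation to C3/C4 is set by the direction of the fold: folding toward the methyl face gives the cis,anti,cis tricycle 7 with the flat rigid anhydride on the convex face, whereas the opposite fold would push both carbonyl groups and the ring oxygen under the new π bond. Periselectivity comes from the substrate, since the competing 6π opening would break the bond shared with the five-membered anhydride and create a strained nine-membered triene, and the quaternary carbons exclude hydrogen shifts and aromatisation. Product 7 no longer absorbs at 254 nm and should accumulate; the facial preference is the one open point of the route.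

Step 5
Reactants: 7 2,3-dimethylbicyclo[2.2.0]hex-5-ene-2,3-dicarboxylic anhydride
Product: 8 2,3-bis(hydroxymethyl)-2,3-dimethylbicyclo[2.2.0]hex-5-ene (meso; CH2OH groups anti to CH=CH)
Conditions: LiAlH4 (excess), THF, 0 → 50 °C; H2O/aq NaOH work-up
Reagents that add atoms: none
Why: Hydride reduction of a cyclic anhydride through the lactone to the 1,4-diol, which touches neither the isolated strained alkene nor any stereocentre and stays below the temperature at which the bicyclohexene reopens.

Step 6
Reactants: 8 2,3-bis(hydroxymethyl)-2,3-dimethylbicyclo[2.2.0]hex-5-ene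
Product: 9 2,3-dimethylbicyclo[2.2.0]hex-5-ene-2,3-dicarbaldehyde (meso; CHO groups anti to CH=CH)
Conditions: (COCl)2, DMSO, CH2Cl2, −78 °C; Et3N, −78 → 0 °C
Reagents that add atoms: none
Why: Swern oxidation activates both hydroxyl groups as alkoxysulfonium ions before base is added, so the hydroxy-aldehyde that would close to a lactol and over-oxidise to the lactone never builds up, and the aldehydes have no α-hydrogen to lose.

Step 7
Reactants: 9 2,3-dimethylbicyclo[2.2.0]hex-5-ene-2,3-dicarbaldehyde; 10 ethyl 2-methylacetoacetate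
Product: 12 diethyl 5,5'-(2,3-dimethylbicyclo[2.2.0]hex-5-ene-2,3-diyl)bis(5-hydroxy-2-methyl-3-oxopentanoate) (mixture of side-chain epimers), via sodium lithium dianion 11 (not isolated)
Conditions: 10 (5 equiv), NaH, THF, 0 °C; n-BuLi, 0 °C; 9, −78 → 0 °C; aq NH4Cl
Reagents that add atoms: none
Why: γ-Selective aldol addition of a β-keto ester dianion, whose unhindered CH2 terminus adds readily to non-enolisable neopentyl aldehydes; excess reagent and warming let any lactolate of the mono-adduct reopen, and the uncontrolled carbinol and α-methyl centres are erased in steps 8 and 9.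

Step 8
Reactants: 12 diethyl 5,5'-(2,3-dimethylbicyclo[2.2.0]hex-5-ene-2,3-diyl)bis(5-hydroxy-2-methyl-3-oxopentanoate)
Product: 13 diethyl 5,5'-(2,3-dimethylbicyclo[2.2.0]hex-5-ene-2,3-diyl)bis(2-methyl-3,5-dioxopentanoate)
Conditions: Dess–Martin periodinane, CH2Cl2, 0 °C → rt
Reagents that add atoms: none
Why: Dess–Martin oxidation is the standard mild conversion of δ-hydroxy-β-keto esters into 3,5-dioxo esters, and the resulting 1,4-diketone cannot dehydrate to a furan because the carbons between the ketones are quaternary.

Step 9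
Reactants: 13 diethyl 5,5'-(2,3-dimethylbicyclo[2.2.0]hex-5-ene-2,3-diyl)bis(2-methyl-3,5-dioxopentanoate)
Product: 14 6,6'-(2,3-dimethylbicyclo[2.2.0]hex-5-ene-2,3-diyl)bis(4-hydroxy-3-methyl-2H-pyran-2-one) (meso)
Conditions: DBU, PhMe, rt → 45 °C; 1 M HCl
Reagents that add atoms: none
Why: Base-induced enol lactonisation, in which the C5 enolate oxygen of each 3,5-dioxo ester attacks its own ester carbonyl and expels ethoxide; both diketones sit as unreactive enolates, which should suppress cross-aldol reaction between the chains.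

Step 10
Reactants: 14 6,6'-(2,3-dimethylbicyclo[2.2.0]hex-5-ene-2,3-diyl)bis(4-hydroxy-3-methyl-2H-pyran-2-one)
Product: 15 6,6'-(2,3-dimethylbicyclo[2.2.0]hex-5-ene-2,3-diyl)bis(4-methoxy-3-methyl-2H-pyran-2-one) (meso)
Conditions: Me2SO4, K2CO3, acetone, 50 °C
Reagents that add atoms: dimethyl sulfate, COS(=O)(=O)OC
Why: O-Alkylation of the vinylogous acid with dimethyl sulfate and carbonate in acetone is the usual way to the 4-methoxy-2-pyranone rather than the 2-methoxy-4-pyranone isomer.

Step 11
Reactants: 15 6,6'-(2,3-dimethylbicyclo[2.2.0]hex-5-ene-2,3-diyl)bis(4-methoxy-3-methyl-2H-pyran-2-one)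
Product: 18 3,4-bis(4-methoxy-3-methyl-2-oxo-2H-pyran-6-yl)-3,4-dimethylcyclobutane-1,2-dicarboxylic acid (meso; carboxyls cis to the methyls), via ozonide 16 (not isolated), via cyclobutane dialdehyde 17 (not isolated)
Conditions: O3, CH2Cl2, −78 °C (Sudan Red 7B end point); PPh3, −78 °C → rt; concentrate; NaClO2, NaH2PO4, 2-methylbut-2-ene, t-BuOH/H2O, 0 °C → rt
Reagents that add atoms: ozone, [O-][O+]=O; sodium chlorite, [Na+].[O-]Cl=O
Why: Ozonolysis followed by Pinnick oxidation; the strained cis-disubstituted cyclobutene should consume ozone far faster than the push–pull pyranone double bonds (dye-controlled end point), and the neutral reduction and buffered, scavenged oxidation leave the epimerisable C1–H and C2–H untouched.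

Step 12
Reactants: 18 3,4-bis(4-methoxy-3-methyl-2-oxo-2H-pyran-6-yl)-3,4-dimethylcyclobutane-1,2-dicarboxylic acid
Product: 19 6,7-bis(4-methoxy-3-methyl-2-oxo-2H-pyran-6-yl)-6,7-dimethyl-3-oxabicyclo[3.2.0]heptane-2,4-dione (meso; anhydride cis to the methyls)
Conditions: Ac2O, 60 °C; evaporate
Reagents that add atoms: none
Why: Dehydrative closure of a cis-1,2-diacid to the five-membered anhydride by anhydride exchange, which also acts as a stereochemical filter because a trans diacid cannot close under these conditions.

Step 13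
Reactants: 19 6,7-bis(4-methoxy-3-methyl-2-oxo-2H-pyran-6-yl)-6,7-dimethyl-3-oxabicyclo[3.2.0]heptane-2,4-dione
Product: 20 (1S,2R,3S,4R)-2-(methoxycarbonyl)-3,4-bis(4-methoxy-3-methyl-2-oxo-2H-pyran-6-yl)-3,4-dimethylcyclobutane-1-carboxylic acid
Conditions: quinidine (1.1 equiv), MeOH (10 equiv), PhMe, −55 °C; 1 M HCl wash
Reagents that add atoms: methanol, CO
Why: Cinchona-alkaloid-mediated desymmetrising methanolysis of a meso cyclic anhydride, in which the quinuclidine nitrogen delivers methanol to one of the two enantiotopic carbonyl groups (the one on C1) and thereby turns the four relative stereocentres of 19 into one absolute array without touching any of them.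

Compound list
1 | buta-1,3-diene | C=CC=C | starting material
2 | 2,3-dimethylmaleic anhydride | CC1=C(C)C(=O)OC1=O | starting material
3 | cis-1,2-dimethylcyclohex-4-ene-1,2-dicarboxylic anhydride (meso) | C[C@]12CC=CC[C@@]1(C)C(=O)OC2=O | intermediate
4 | (±)-trans-4,5-dibromo-cis-1,2-dimethylcyclohexane-1,2-dicarboxylic anhydride (one enantiomer drawn) | C[C@]12C[C@H](Br)[C@@H](Br)C[C@@]1(C)C(=O)OC2=O | intermediate
5 | (±)-5-bromo-cis-1,2-dimethylcyclohex-3-ene-1,2-dicarboxylic anhydride (C–Br configuration not defined) | C[C@]12C=CC(Br)C[C@@]1(C)C(=O)OC2=O | intermediate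
6 | cis-1,2-dimethylcyclohexa-3,5-diene-1,2-dicarboxylic anhydride (meso) | C[C@]12C=CC=C[C@@]1(C)C(=O)OC2=O | intermediate
7 | 2,3-dimethylbicyclo[2.2.0]hex-5-ene-2,3-dicarboxylic anhydride, anhydride anti to CH=CH (meso) | C1=C[C@@H]2[C@H]1[C@@](C)(C(=O)OC3=O)[C@]23C | intermediate
8 | 2,3-bis(hydroxymethyl)-2,3-dimethylbicyclo[2.2.0]hex-5-ene, CH2OH anti to CH=CH (meso) | C1=C[C@@H]2[C@H]1[C@@](C)(CO)[C@]2(CO)C | intermediate
9 | 2,3-dimethylbicyclo[2.2.0]hex-5-ene-2,3-dicarbaldehyde, CHO anti to CH=CH (meso) | C1=C[C@@H]2[C@H]1[C@@](C)(C=O)[C@]2(C=O)C | intermediate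
10 | ethyl 2-methylacetoacetate | CCOC(=O)C(C)C(C)=O | starting material
11 | sodium lithium dianion (bis-enolate) of ethyl 2-methylacetoacetate | [Na+].[Li+].C=C([O-])C(C)=C([O-])OCC | intermediate
12 | bis-aldol: diethyl 5,5'-(2,3-dimethylbicyclo[2.2.0]hex-5-ene-2,3-diyl)bis(5-hydroxy-2-methyl-3-oxopentanoate), side-chain epimers | C1=C[C@@H]2[C@H]1[C@@](C)(C(O)CC(=O)C(C)C(=O)OCC)[C@]2(C(O)CC(=O)C(C)C(=O)OCC)C | intermediate
13 | tetraketone: diethyl 5,5'-(2,3-dimethylbicyclo[2.2.0]hex-5-ene-2,3-diyl)bis(2-methyl-3,5-dioxopentanoate) | C1=C[C@@H]2[C@H]1[C@@](C)(C(=O)CC(=O)C(C)C(=O)OCC)[C@]2(C(=O)CC(=O)C(C)C(=O)OCC)C | intermediate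
14 | bis(4-hydroxy-3-methyl-2-oxopyran-6-yl) bicyclohexene, pyranones anti to CH=CH (meso) | C1=C[C@@H]2[C@H]1[C@@](C)(c3cc(O)c(C)c(=O)o3)[C@]2(c3cc(O)c(C)c(=O)o3)C | intermediate
15 | bis(4-methoxy-3-methyl-2-oxopyran-6-yl) bicyclohexene, pyranones anti to CH=CH (meso) | C1=C[C@@H]2[C@H]1[C@@](C)(c3cc(OC)c(C)c(=O)o3)[C@]2(c3cc(OC)c(C)c(=O)o3)C | intermediate
16 | secondary ozonide of 15 (1,2,4-trioxolane bridging the carbons on C1 and C2; acetal carbons not assigned) | C12OOC(O1)[C@@H]3[C@@](C)(c4cc(OC)c(C)c(=O)o4)[C@@](C)(c4cc(OC)c(C)c(=O)o4)[C@H]23 | intermediate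
17 | 3,4-bis(4-methoxy-3-methyl-2-oxopyran-6-yl)-3,4-dimethylcyclobutane-1,2-dicarbaldehyde, CHO cis to CH3 (meso) | O=C[C@@H]1[C@H](C=O)[C@@](C)(c2cc(OC)c(C)c(=O)o2)[C@@]1(C)c1cc(OC)c(C)c(=O)o1 | intermediate
18 | corresponding cis-1,2-dicarboxylic acid, CO2H cis to CH3 (meso) | OC(=O)[C@@H]1[C@H](C(=O)O)[C@@](C)(c2cc(OC)c(C)c(=O)o2)[C@@]1(C)c1cc(OC)c(C)c(=O)o1 | intermediate
19 | corresponding cyclic anhydride, anhydride cis to CH3 and trans to the pyranones (meso) | O=C1OC(=O)[C@@H]2[C@H]1[C@@](C)(c3cc(OC)c(C)c(=O)o3)[C@@]2(C)c4cc(OC)c(C)c(=O)o4 | intermediate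
20 | (1S,2R,3S,4R)-2-(methoxycarbonyl)-3,4-bis(4-methoxy-3-methyl-2-oxo-2H-pyran-6-yl)-3,4-dimethylcyclobutane-1-carboxylic acid | COC(=O)[C@@H]1[C@H](C(=O)O)[C@@](C)(c2cc(OC)c(C)c(=O)o2)[C@@]1(C)c1cc(OC)c(C)c(=O)o1 | target

Total step count: 13. Longest linear sequence: 13 steps (from 1 and 2).

Steps most likely to fail

**Step 4.** The fold may go toward the anhydride face instead of the methyl face, or follow both modes.
- Any syn anhydride F1 can be returned to 6 by thermal ring opening (xylene, about 140 °C) and irradiated again.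

**Step 7.** The second addition may stall because the alkoxide of the mono-adduct closes onto the neighbouring formyl group, and retro-aldol loss on warming may add to this. The fallback builds each pyranone from a methyl ketone and a C3 diacid chloride instead of from an aldehyde and a C5 dianion.
- Setting out from 9, excess MeMgBr (THF, 0 °C → rt) should give bis(1-hydroxyethyl) compound F2. Small hard organometallics add routinely to lactolates.
- Swern oxidation gives diketone F3, and TMSOTf/Et3N gives bis(silyl enol ether) F4.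
- C-acylation then O-acylation of F4 with methylmalonyl dichloride (Et2O, −78 °C → rt) closes both 4-hydroxy-3-methylpyranones and rejoins the route at 14.

**Step 13.** Discrimination between the two carbonyl groups may be poor, or the opening sluggish, because the methyl groups flank the anhydride. The fallback uses a covalent chiral auxiliary and separation instead of reagent-controlled desymmetrisation.
- Setting out from 19, lithium (R)-1-phenylethoxide (THF, −78 °C) opens the anhydride to two chromatographically separable hemiesters: C2-(1-phenylethyl) hemiester F5 and C1-(1-phenylethyl) hemiester F6.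
- F5 is methylated with TMSCHN2 to mixed diester F7.
- Acidolysis of the benzylic ester of F7 (TFA, Et3SiH, CH2Cl2) gives 20.
- The same acidolysis returns F6 to 18 for another pass.

Further compounds
F1 | step 4 | 2,3-dimethylbicyclo[2.2.0]hex-5-ene-2,3-dicarboxylic anhydride, anhydride syn to CH=CH (meso) | C1=C[C@H]2[C@@H]1[C@@](C)(C(=O)OC3=O)[C@]23C
F2 | step 7 | 2,3-bis(1-hydroxyethyl)-2,3-dimethylbicyclo[2.2.0]hex-5-ene, substituents anti to CH=CH (carbinol epimers) | C1=C[C@@H]2[C@H]1[C@@](C)(C(C)O)[C@]2(C(C)O)C
F3 | step 7 | 2,3-diacetyl-2,3-dimethylbicyclo[2.2.0]hex-5-ene, acetyl groups anti to CH=CH (meso) | C1=C[C@@H]2[C@H]1[C@@](C)(C(C)=O)[C@]2(C(C)=O)C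
F4 | step 7 | 2,3-dimethyl-2,3-bis[1-(trimethylsilyloxy)vinyl]bicyclo[2.2.0]hex-5-ene (meso) | C1=C[C@@H]2[C@H]1[C@@](C)(C(=C)O[Si](C)(C)C)[C@]2(C(=C)O[Si](C)(C)C)C
F5 | step 13 | hemiester with (R)-1-phenylethyl ester on the C2 carboxyl and free acid on C1 | OC(=O)[C@@H]1[C@H](C(=O)O[C@H](C)c2ccccc2)[C@@](C)(c2cc(OC)c(C)c(=O)o2)[C@@]1(C)c1cc(OC)c(C)c(=O)o1
F6 | step 13 | hemiester with (R)-1-phenylethyl ester on the C1 carboxyl and free acid on C2 | O=C(O[C@H](C)c2ccccc2)[C@@H]1[C@H](C(=O)O)[C@@](C)(c2cc(OC)c(C)c(=O)o2)[C@@]1(C)c1cc(OC)c(C)c(=O)o1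
F7 | step 13 | mixed diester, methyl ester on C1 and (R)-1-phenylethyl ester on C2 | COC(=O)[C@@H]1[C@H](C(=O)O[C@H](C)c2ccccc2)[C@@](C)(c2cc(OC)c(C)c(=O)o2)[C@@]1(C)c1cc(OC)c(C)c(=O)o1
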